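# Marchantinquinone: total synthesis proposal

## Analysis of the target

- Marchantinquinone 20 (C28H22O5) is an 18-membered cyclic bis(bibenzyl). Four six-membered rings lie in the large ring: ring A (1,4-phenylene), ring B (a phenol), ring C (1,3-phenylene) and ring D (a 1,4-benzoquinone bridged through neighbouring atoms).
- The sequence is D–C7H2–C8H2–A–O–B–C7′H2–C8′H2–C–O–D. In ring B the free OH is ortho to the ether oxygen and para to C7′.
- Ring D locants: C1 is the carbonyl next to C2, C2 bears C7, C3 bears the ether oxygen to ring C, C4 is the second carbonyl, and C5H=C6H is unsubstituted.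
- There is no stereocentre and no stereogenic double bond, so stereocontrol is not an issue.
- Sensitive groups:
  - the aryloxyquinone, a vinylogous aryl ester that nucleophiles and bases cleave;
  - the bare C5=C6 Michael acceptor;
  - the para-alkylphenol of ring B, which can over-oxidise to a quinone methide or an ortho-quinone;
  - four benzylic CH2 groups.
- The difficulties are the entropic cost of the macrocycle, the fixed order of four different rings, and the C3–O bond, which is flanked by C2-alkyl and C4-oxygen. The quinone must also be unveiled next to an oxidisable phenol.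
- The feature exploited is the triad O=C1–C2(C7)=C3–O(ring C). Its two oxygens sit 1,3 around the alkylated carbon C2, which is the retron of a 2-alkylcyclohexane-1,3-dione.
- C4=O (para to C1) and the C5=C6 unsaturation carry no carbon substituent, so both can be added by oxidation after the ring is closed.

## Retrosynthetic reasoning

**20 ⇒ 18 (via 19).** Only the O–benzyl bond on ring B is cut. The ring B oxygen must stay masked while another phenoxide closes the ring and while ring D is oxidised. Hydrogenolysis reduces the quinone reversibly to 19, and one equivalent of a mild oxidant restores it.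

**18 ⇒ 17.** The C4=O oxygen is removed. In 17 the C1 hydroxyl is the only free phenol, and its para position C4 is free. A radical phenol oxidation therefore has an intrinsic preference for C4. This is a late C–H oxygenation that spares the route a 1,2,4-trioxygenated ring D building block.

**17 ⇒ 14.** The C5=C6 unsaturation is removed, so ring D becomes a 3-aryloxy-2-alkylcyclohex-2-enone. Any dehydrogenation within C4–C5–C6 of 14 gives a keto tautomer of 17. The regiochemistry of enolisation therefore does not matter.

**14 ⇒ 12 (via 13), the key disconnection.**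
- The C3–O bond is cut, and the macrocycle opens at its most hindered bond.
- At the cyclohexenone level this bond is a vinylogous ester. Ring D is then the electrophile (a vinylogous acid chloride) and the ring C phenol the nucleophile, with no metal and no activating group to remove.
- Closing the same bond at the quinone oxidation level was rejected. The unsubstituted C5=C6 would be the more accessible acceptor, base would tautomerise the alkylquinone towards a quinone methide, and a tether of this length cannot tell C3 from C5 or C6.
- In 12 these positions are saturated, and C3 is the only electrophilic sp2 carbon with a leaving group.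

**12 ⇒ 11 ⇒ 8 + 9.** The C3–Cl bond goes back to the enol of dione 11. The C2–C7 bond is then cut to arylacetaldehyde 8 and cyclohexane-1,3-dione 9. Because 9 and 11 have two equivalent carbonyl groups, neither the alkylation at C2 nor the chlorination has a regiochemical choice. A condensation/transfer-hydrogenation sequence is used because direct C-alkylation of 9 with a phenethyl halide would suffer from O-alkylation and elimination.

**8 ⇒ 7 ⇒ 4 + 5.** After adjusting the alcohol/aldehyde oxidation level, the C8′–C(aryl, ring C) bond is cut. A hydroboration/B-alkyl cross-coupling gives the saturated bridge directly. A cut at C7′=C8′ would need a stilbene hydrogenation that the benzyl ether would not survive. Ring C enters last among the arenes, so its silyl ether never meets hot carbonate.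

**4 ⇒ 3 ⇒ 1 + 2.** The vinyl group goes back to the aldehyde of 3. The O–C(ring A) bond is cut to phenol 1 and aryl iodide 2. This is the unhindered ether, an ordinary intermolecular copper coupling, and 2 already carries C7 and C8.

## Alternatives that were turned down

**Alternative 1:** the textbook route cuts C7–C8.
- *Forward key step:* intramolecular Wittig reaction of phosphonium aldehyde A1 to the macrocyclic stilbene A2 (E/Z mixture). Hydrogenation follows, then oxidative demethylation of the 1,4-dimethoxy ring D.
- *Why turned down:*
  - The hindered C3–O ether must first be made by copper chemistry on a fully substituted ring D aldehyde.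
  - Two pairs of benzylic carbons must be told apart with protecting groups and taken through CHO → CH2OH → CH2Br → phosphonium chains.
  - The alkene must then be removed again.
  - The final cerium(IV) oxidation must distinguish ring D from the electron-rich ring B.
  - The key step forms only an unhindered C=C bond, and the route is about half as long again.

**Alternative 2:** cut the unhindered ether O–C(ring B).
- *Forward key step:* copper-catalysed Ullmann macrocyclisation of bromophenol A3 to the dimethoxy macrocycle A4, then oxidative demethylation to reach 18.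
- *Why turned down:*
  - A catalytic bimolecular step (substrate plus copper) is slowed by the very dilution the ring closure needs.
  - The harder C3–O ether is only moved to an earlier intermolecular coupling at a di-ortho-substituted carbon.
  - Ring D must again be carried as a dimethyl ether, with the same oxidant selectivity problem at the end.

**Alternative 3:** cut the C5=C6 two-carbon unit out of ring D.
- *Forward key step:* vinyl-metal addition to the macrocyclic cyclobutenedione A5 gives 4-hydroxy-4-vinylcyclobutenone A6. A thermal 4π-opening/6π-closure (Moore-type ring expansion) and oxidation follow.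
- *Why turned down:*
  - The regiochemistry is as clean as in the chosen route, but the ring expansion does not close the macrocycle. That still has to be done at the same C3–O bond on a semisquaric chloride.
  - Reaching that chloride needs a phenethyllithium, a squarate addition, a hydrolysis and a chlorination, about four more steps.
  - The hard vinyl nucleophile can displace the aryloxide of A5 and reopen the ring.

Key step: step 7

Assumption: the target SMILES holds no stereocentre and no stereogenic double bond, and the 18-membered ring is taken as conformationally mobile. The compound is therefore treated as achiral, and no step has to set or keep a configuration.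

## Route

Step 1
Reactants: 1 4-(benzyloxy)-3-hydroxybenzaldehyde; 2 2-(4-iodophenyl)ethan-1-ol
Product: 3 4-(benzyloxy)-3-[4-(2-hydroxyethyl)phenoxy]benzaldehyde
Conditions: CuI (10 mol %), N,N-dimethylglycine·HCl (30 mol %), Cs2CO3, dioxane, 90 °C
Reagents that add atoms: none
Why: Ligand-accelerated Ullmann diaryl ether coupling; the phenoxide of 1 is arylated by the unhindered aryl iodide at a temperature at which a primary alcohol and a non-enolisable aldehyde are spectators. The only ortho neighbour of the new bond is OBn.

Step 2
Reactants: 3 4-(benzyloxy)-3-[4-(2-hydroxyethyl)phenoxy]benzaldehyde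
Product: 4 2-{4-[2-(benzyloxy)-5-ethenylphenoxy]phenyl}ethan-1-ol
Conditions: Ph3PCH3Br (2.5 equiv), KOtBu (2.4 equiv), THF, 0 °C to rt
Reagents that add atoms: methyltriphenylphosphonium bromide C[P+](c1ccccc1)(c1ccccc1)c1ccccc1.[Br-]
Why: Wittig methylenation of an aromatic aldehyde; the extra equivalent of base only deprotonates the alcohol, which returns on work-up.

Step 3
Reactants: 4 2-{4-[2-(benzyloxy)-5-ethenylphenoxy]phenyl}ethan-1-ol; 5 (3-bromophenoxy)tri(propan-2-yl)silane
Product: 7 2-{4-[2-(benzyloxy)-5-(2-{3-[(triisopropylsilyl)oxy]phenyl}ethyl)phenoxy]phenyl}ethan-1-ol, via bis(9-BBN) adduct 6 (not isolated)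
Conditions: 9-BBN (2.2 equiv), THF, rt; then 5, PdCl2(dppf) (5 mol %), aq K3PO4, THF/DMF, 60 °C
Reagents that add atoms: none
Why: Anti-Markovnikov hydroboration of the styrene (the second equivalent of borane is taken up by the OH group) followed by B-alkyl Suzuki–Miyaura coupling gives the saturated C7′–C8′ bridge directly, so the benzyl ether never meets hydrogen. The aryl TIPS ether should tolerate aqueous phosphate.

Step 4
Reactants: 7 2-{4-[2-(benzyloxy)-5-(2-{3-[(triisopropylsilyl)oxy]phenyl}ethyl)phenoxy]phenyl}ethan-1-ol
Product: 8 2-{4-[2-(benzyloxy)-5-(2-{3-[(triisopropylsilyl)oxy]phenyl}ethyl)phenoxy]phenyl}acetaldehyde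
Conditions: Dess–Martin periodinane, CH2Cl2, 0 °C to rt; used without storage
Reagents that add atoms: none
Why: Dess–Martin oxidation stops at the aldehyde under near-neutral conditions, which an enolisable arylacetaldehyde needs; ethers and the silyl ether are inert.

Step 5
Reactants: 8 2-{4-[2-(benzyloxy)-5-(2-{3-[(triisopropylsilyl)oxy]phenyl}ethyl)phenoxy]phenyl}acetaldehyde; 9 cyclohexane-1,3-dione
Product: 11 2-[2-(4-{2-(benzyloxy)-5-[2-(3-{(triisopropylsilyl)oxy}phenyl)ethyl]phenoxy}phenyl)ethyl]cyclohexane-1,3-dione, via alkylidene dione 10 (not isolated)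
Conditions: L-proline (20 mol %), Hantzsch ester (1.1 equiv), CH2Cl2, rt
Reagents that add atoms: none
Why: Organocatalytic three-component reductive alkylation: Knoevenagel condensation to 10, then transfer hydrogenation of this very electrophilic alkene by the Hantzsch ester. This gives clean C2-monoalkylation and forms the C2–C7 bond.

Step 6
Reactants: 11 2-[2-(4-{2-(benzyloxy)-5-[2-(3-{(triisopropylsilyl)oxy}phenyl)ethyl]phenoxy}phenyl)ethyl]cyclohexane-1,3-dione
Product: 12 3-chloro-2-[2-(4-{2-(benzyloxy)-5-[2-(3-{(triisopropylsilyl)oxy}phenyl)ethyl]phenoxy}phenyl)ethyl]cyclohex-2-en-1-one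
Conditions: (COCl)2 (1.5 equiv), DMF (cat.), CH2Cl2, 0 °C to rt
Reagents that add atoms: oxalyl chloride O=C(Cl)C(=O)Cl
Why: Vilsmeier-type conversion of the enol of a 1,3-diketone into the β-chloroenone (vinylogous acid to vinylogous acid chloride), standard for 2-alkylcyclohexane-1,3-diones. The two carbonyl groups of 11 are equivalent, so only one chloroenone can form.

Step 7
Reactants: 12 3-chloro-2-[2-(4-{2-(benzyloxy)-5-[2-(3-{(triisopropylsilyl)oxy}phenyl)ethyl]phenoxy}phenyl)ethyl]cyclohex-2-en-1-one
Product: 14 macrocyclic vinylogous aryl ester (18-membered ring; ring D = 3-aryloxy-2-alkylcyclohex-2-en-1-one, ring B O-benzyl), via caesium phenoxide 13 (not isolated)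
Conditions: CsF (5 equiv), 18-crown-6 (20 mol %), 4 Å MS, MeCN, 70 °C; 12 added by syringe pump over 12 h (final 1 mM)
Reagents that add atoms: none
Why: Fluoride removes the TIPS group and releases phenoxide 13 slowly and at very low stationary concentration; its oxygen adds to C3, the β-carbon of the chloroenone, to give a tetrahedral enolate that expels chloride (addition–elimination), which restores C2=C3 inside ring D. The closest known reaction types are the base-mediated preparation of 3-aryloxycyclohex-2-enones from 3-chlorocyclohex-2-enones (2-alkyl members included) and phenols, and fluoride-triggered aryl ether closures of silyl-protected phenols. One ring is closed, the 18-membered macrocycle, by an 18-endo-trig addition (C2 and C3 both end up in the large ring), and no stereocentre is formed. Site selectivity: C3 is the only carbon of 12 with a leaving group and the only Michael position, because C4=O and C5=C6 of the later quinone do not yet exist, and attack at C1=O is reversible and unproductive. Constitutional selectivity was already fixed by the equivalence of the two carbonyl groups of 11. The benzyl ether on ring B decides between the two phenolic oxygens, and the caesium counter-ion in a dipolar aprotic solvent favours O- over C-attack of the phenoxide. Ring closure is favoured over oligomerisation by the slow addition and slow desilylation, and aryloxide exchange at vinylogous esters is reversible, so open oligomers can still be corrected to the monomeric ring at 1 mM. The crowding at C3 costs rate but not selectivity, since the nucleophile approaches perpendicular to the enone plane and not in the plane, as a metal-mediated arylation at a di-ortho-substituted arene carbon would require.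

Step 8
Reactants: 14 macrocyclic vinylogous aryl ester
Product: 17 macrocyclic phenol (ring D = 2-alkyl-3-aryloxyphenol, OH at C1; ring B O-benzyl), via racemic C6-phenylselanyl ketone 15 (not isolated), via cross-conjugated cyclohexa-2,5-dienone 16 (not isolated)
Conditions: LDA (1.1 equiv), THF, −78 °C; PhSeCl, −78 °C; then H2O2 (2 equiv), pyridine, CH2Cl2, 0 °C to rt
Reagents that add atoms: none
Why: Kinetic α′-deprotonation of a vinylogous ester at C6, selenenylation and selenoxide syn-elimination, the standard way from 3-alkoxycyclohexenones to resorcinol monoethers. Dienone 16 is the keto tautomer of 17 and aromatises at once; the stereocentre of 15 is racemic and is destroyed in the same operation.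

Step 9
Reactants: 17 macrocyclic phenol
Product: 18 O-benzylmarchantinquinone (ring D = 2-alkyl-3-aryloxy-1,4-benzoquinone; ring B O-benzyl)
Conditions: (KSO3)2NO (2.5 equiv), KH2PO4 buffer, acetone/THF/H2O, rt
Reagents that add atoms: potassium nitrosodisulfonate (Fremy's salt) [K+].[K+].[O]N(S(=O)(=O)[O-])S(=O)(=O)[O-]
Why: Teuber oxidation: hydrogen abstraction from the only free phenol and radical coupling at the free para carbon C4 give the para-quinone, the normal outcome whenever the para position is open. Aryl ethers, the benzyl ether and the benzylic CH2 groups do not react with this reagent.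

Step 10
Reactants: 18 O-benzylmarchantinquinone
Product: 20 marchantinquinone, via hydroquinone 19 (not isolated)
Conditions: H2 (1 atm), Pd/C, EtOAc/THF, rt; filter under N2; then DDQ (1.0 equiv), 0 °C
Reagents that add atoms: none
Why: Hydrogenolysis of the aryl benzyl ether, during which the quinone is reduced reversibly to 19. One equivalent of DDQ restores the quinone, because the electron-rich hydroquinone is oxidised far faster than the para-alkylphenol of ring B.

## Compound list

1 | 4-(benzyloxy)-3-hydroxybenzaldehyde | O=Cc1ccc(OCc2ccccc2)c(O)c1 | starting material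
2 | 2-(4-iodophenyl)ethan-1-ol | OCCc1ccc(I)cc1 | starting material
3 | 4-(benzyloxy)-3-[4-(2-hydroxyethyl)phenoxy]benzaldehyde | O=Cc1ccc(OCc2ccccc2)c(Oc2ccc(CCO)cc2)c1 | intermediate
4 | 2-{4-[2-(benzyloxy)-5-ethenylphenoxy]phenyl}ethan-1-ol | C=Cc1ccc(OCc2ccccc2)c(Oc2ccc(CCO)cc2)c1 | intermediate
5 | (3-bromophenoxy)tri(propan-2-yl)silane (catalogue compound; also one step from 3-bromophenol) | CC(C)[Si](Oc1cccc(Br)c1)(C(C)C)C(C)C | starting material
6 | bis(9-BBN) adduct of 4 (B-alkyl at C8′, O-borinate at the alcohol) | C(Cc1ccc(OCc2ccccc2)c(Oc2ccc(CCOB3C4CCCC3CCC4)cc2)c1)B1C2CCCC1CCC2 | intermediate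
7 | 2-{4-[2-(benzyloxy)-5-(2-{3-[(triisopropylsilyl)oxy]phenyl}ethyl)phenoxy]phenyl}ethan-1-ol | OCCc1ccc(Oc2cc(CCc3cccc(O[Si](C(C)C)(C(C)C)C(C)C)c3)ccc2OCc2ccccc2)cc1 | intermediate
8 | 2-{4-[2-(benzyloxy)-5-(2-{3-[(triisopropylsilyl)oxy]phenyl}ethyl)phenoxy]phenyl}acetaldehyde | O=CCc1ccc(Oc2cc(CCc3cccc(O[Si](C(C)C)(C(C)C)C(C)C)c3)ccc2OCc2ccccc2)cc1 | intermediate
9 | cyclohexane-1,3-dione | O=C1CCCC(=O)C1 | starting material
10 | 2-(2-arylethylidene)cyclohexane-1,3-dione (Knoevenagel product of 8 and 9) | O=C1CCCC(=O)C1=CCc1ccc(Oc2cc(CCc3cccc(O[Si](C(C)C)(C(C)C)C(C)C)c3)ccc2OCc2ccccc2)cc1 | intermediate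
11 | 2-(2-arylethyl)cyclohexane-1,3-dione (seco-dione) | O=C1CCCC(=O)C1CCc1ccc(Oc2cc(CCc3cccc(O[Si](C(C)C)(C(C)C)C(C)C)c3)ccc2OCc2ccccc2)cc1 | intermediate
12 | 3-chloro-2-(2-arylethyl)cyclohex-2-en-1-one (seco-chloroenone) | O=C1CCCC(Cl)=C1CCc1ccc(Oc2cc(CCc3cccc(O[Si](C(C)C)(C(C)C)C(C)C)c3)ccc2OCc2ccccc2)cc1 | intermediate
13 | caesium phenoxide from 12 | O=C1CCCC(Cl)=C1CCc1ccc(Oc2cc(CCc3cccc([O-])c3)ccc2OCc2ccccc2)cc1.[Cs+] | intermediate
14 | macrocyclic vinylogous aryl ester | O=C1CCCC2=C1CCc1ccc(cc1)Oc1cc(ccc1OCc1ccccc1)CCc1cccc(c1)O2 | intermediate
15 | C6-phenylselanyl derivative of 14 (racemic) | O=C1C(CCC2=C1CCc1ccc(cc1)Oc1cc(ccc1OCc1ccccc1)CCc1cccc(c1)O2)[Se]c1ccccc1 | intermediate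
16 | cross-conjugated dienone (keto tautomer of 17) | O=C1C=CCC2=C1CCc1ccc(cc1)Oc1cc(ccc1OCc1ccccc1)CCc1cccc(c1)O2 | intermediate
17 | macrocyclic phenol | Oc1cccc2c1CCc1ccc(cc1)Oc1cc(ccc1OCc1ccccc1)CCc1cccc(c1)O2 | intermediate
18 | O-benzylmarchantinquinone | O=C1C=CC(=O)C2=C1CCc1ccc(cc1)Oc1cc(ccc1OCc1ccccc1)CCc1cccc(c1)O2 | intermediate
19 | dihydromarchantinquinone (hydroquinone) | Oc1ccc(O)c2c1CCc1ccc(cc1)Oc1cc(ccc1O)CCc1cccc(c1)O2 | intermediate
20 | marchantinquinone | O=C1C=CC(=O)C2=C1CCc1ccc(cc1)Oc1cc(ccc1O)CCc1cccc(c1)O2 | target

## Step count and least certain steps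

Total step count: 10. Longest linear sequence: 10 (from 1 and 2 to 20); 5 and 9 enter as purchased.

**Step 7 (key step).**
- *What may go wrong:* oligomerisation, because addition to a tetrasubstituted β-carbon is slow and the ring closure then loses its advantage over intermolecular attack. The second risk is hydrolysis of the chloroenone by traces of water liberated with the fluoride.
- *Fallback:* the hindered bond is made intermolecularly and the ring is closed elsewhere. It sets out from 4 and returns at 14.
  1. Ring C is left off, and 4 is oxidised with Dess–Martin periodinane to the vinyl-substituted arylacetaldehyde F1.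
  2. Reductive alkylation with 9 gives the dione F2.
  3. Oxalyl chloride gives the chloroenone F3.
  4. 3-Iodophenol with K2CO3 in DMF at normal concentration gives the iodoaryl vinylogous ester F4.
  5. 9-BBN hydroborates the styrene to the alkylborane F5. The vinylogous ester carbonyl behaves like an ester towards this borane.
  6. A B-alkyl Suzuki macrocyclisation (PdCl2(dppf), AsPh3, Cs2CO3, DMF/THF/H2O, high dilution) closes the ring at the C8′–aryl bond to give 14.

**Step 5.**
- *What may go wrong:* tautomerisation of the Knoevenagel alkene into conjugation with ring A before hydride transfer, self-aldol reaction of the arylacetaldehyde through its enamine, or Michael addition of a second dione.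
- *Fallback:* the condensation is replaced by an SN2 alkylation of a masked dione carbanion. It sets out from 7 and returns at 11.
  1. I2/PPh3/imidazole gives the primary iodide F6.
  2. F6 alkylates 1,5-dimethoxycyclohexa-1,4-diene, lithiated at C6 with t-BuLi, to give the bis(enol ether) F7.
  3. Dilute HCl in acetone hydrolyses F7 to 11.

**Step 8.**
- *What may go wrong:* proton exchange between enolate and selenide, which gives incomplete conversion or double selenenylation. The new electron-rich phenol may also be over-oxidised by peroxide and selenium(IV) species.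
- *Fallback:* no chalcogen and no peroxide. It sets out from 14 and returns at 17.
  1. The enolate is trapped with TMSCl as the isolable silyl dienol ether F8.
  2. F8 is dehydrogenated by Pd(OAc)2 in MeCN (Saegusa–Ito reaction, β-hydride elimination from a palladium enolate) through 16 to 17.

**Step 9.**
- *What may go wrong:* slow reaction, because the lipophilic macrocycle and the water-bound radical salt hardly share a phase. Prolonged exposure would then allow attack at the ortho carbon C6.
- *Fallback:* a two-electron oxidation in an organic solvent. It sets out from 17 and returns at 18.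
  1. PhI(OAc)2 (2 equiv) in methanol gives the para-quinone monoketal F9.
  2. Dilute aqueous acid hydrolyses F9 to 18.

**Step 10.**
- *What may go wrong:* overshoot of the re-oxidation, that is, oxidation of the freed para-alkylphenol of ring B towards a quinone methide. Incomplete hydrogenolysis on a catalyst poisoned by quinone or hydroquinone is the other risk.
- *Fallback:* the order of deprotection and oxidation is reversed. It sets out from 17 and returns at 20.
  1. Hydrogenolysis of 17 gives the bisphenol F10.
  2. Co(salen)/O2 in DMF oxidises only the phenol whose para position is free (ring D), which gives 20.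

## Further compounds

F1 | step 7 | 2-{4-[2-(benzyloxy)-5-ethenylphenoxy]phenyl}acetaldehyde | C=Cc1ccc(OCc2ccccc2)c(Oc2ccc(CC=O)cc2)c1
F2 | step 7 | 2-(2-{4-[2-(benzyloxy)-5-ethenylphenoxy]phenyl}ethyl)cyclohexane-1,3-dione | C=Cc1ccc(OCc2ccccc2)c(Oc2ccc(CCC3C(=O)CCCC3=O)cc2)c1
F3 | step 7 | 2-(2-{4-[2-(benzyloxy)-5-ethenylphenoxy]phenyl}ethyl)-3-chlorocyclohex-2-en-1-one | C=Cc1ccc(OCc2ccccc2)c(Oc2ccc(CCC3=C(Cl)CCCC3=O)cc2)c1
F4 | step 7 | 2-(2-{4-[2-(benzyloxy)-5-ethenylphenoxy]phenyl}ethyl)-3-(3-iodophenoxy)cyclohex-2-en-1-one | C=Cc1ccc(OCc2ccccc2)c(Oc2ccc(CCC3=C(Oc4cccc(I)c4)CCCC3=O)cc2)c1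
F5 | step 7 | B-alkyl-9-BBN from F4 | O=C1CCCC(Oc2cccc(I)c2)=C1CCc1ccc(Oc2cc(CCB3C4CCCC3CCC4)ccc2OCc2ccccc2)cc1
F6 | step 5 | primary iodide from 7 | ICCc1ccc(Oc2cc(CCc3cccc(O[Si](C(C)C)(C(C)C)C(C)C)c3)ccc2OCc2ccccc2)cc1
F7 | step 5 | 6-(2-arylethyl)-1,5-dimethoxycyclohexa-1,4-diene | COC1=CCC=C(OC)C1CCc1ccc(Oc2cc(CCc3cccc(O[Si](C(C)C)(C(C)C)C(C)C)c3)ccc2OCc2ccccc2)cc1
F8 | step 8 | trimethylsilyl dienol ether of 14 | C[Si](C)(C)OC1=CCCC2=C1CCc1ccc(cc1)Oc1cc(ccc1OCc1ccccc1)CCc1cccc(c1)O2
F9 | step 9 | para-quinone C4 dimethyl monoketal | O=C1C=CC(OC)(OC)C2=C1CCc1ccc(cc1)Oc1cc(ccc1OCc1ccccc1)CCc1cccc(c1)O2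
F10 | step 10 | macrocyclic bisphenol (debenzylated 17) | Oc1cccc2c1CCc1ccc(cc1)Oc1cc(ccc1O)CCc1cccc(c1)O2
A1 | alternative 1 | seco phosphonium aldehyde | O=Cc1c(OC)ccc(OC)c1Oc1cccc(CCc2ccc(OCc3ccccc3)c(Oc3ccc(C[P+](c4ccccc4)(c4ccccc4)c4ccccc4)cc3)c2)c1.[Br-]
A2 | alternative 1 | macrocyclic C7=C8 stilbene (E/Z mixture) | COc1ccc(OC)c2c1C=Cc1ccc(cc1)Oc1cc(ccc1OCc1ccccc1)CCc1cccc(c1)O2
A3 | alternative 2 | seco bromophenol | Oc1ccc(CCc2c(OC)ccc(OC)c2Oc2cccc(CCc3ccc(OCc4ccccc4)c(Br)c3)c2)cc1
A4 | alternative 2 | macrocycle with 1,4-dimethoxy ring D | COc1ccc(OC)c2c1CCc1ccc(cc1)Oc1cc(ccc1OCc1ccccc1)CCc1cccc(c1)O2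
A5 | alternative 3 | macrocyclic 3-aryloxy-4-alkylcyclobutene-1,2-dione | O=C1C(=O)C2=C1CCc1ccc(cc1)Oc1cc(ccc1OCc1ccccc1)CCc1cccc(c1)O2
A6 | alternative 3 | macrocyclic 4-hydroxy-4-vinylcyclobutenone (racemic) | O=C1C(O)(C=C)C2=C1CCc1ccc(cc1)Oc1cc(ccc1OCc1ccccc1)CCc1cccc(c1)O2
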